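**Plan**

1. Retrosynthetic cuts, in order: (i) the three O–benzyl bonds (O7, O3', O4'). (ii) C4–H, back to the flat 4-arylcoumarin 19. (iii) In one cut, C4–C4a and O1–C8a, back to aryl β-iodocinnamate 15, in which O1 still sits on C4a. (iv) The ester bond C2–O1 (phenol 8 + acid 14). (v) C6–CH2 of the bibenzyl.
2. Enabling feature: in benzo ring A (C4a, C5, C6, C7, C8, C8a), O7 is para to C4a and O1 sits on the adjacent C8a. Ring A is therefore a hydroquinone in disguise: a C4 radical can attack the ipso carbon that carries the ester oxygen, and that oxygen then moves to C8a.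
3. Forward order: side chain onto ring A (steps 1–3), C3 acid on ring B (steps 4–6), ester link (step 7), radical cascade that closes the pyranone ring through a transient spirolactone (step 8), then reduction and debenzylation (steps 9, 10).
4. Stereochemistry: C4 is the only stereocentre. It is set in step 9 by ligand-controlled Cu–H conjugate reduction of 19 and is not touched afterwards. The alkene geometry of 15 does not matter, because both isomers give the same linear vinyl radical.

Key step: step 8

Remark on locants: coumarin numbering (O1, C2, C3, C4, C4a, C5–C8, C8a) is used for these atoms in all intermediates. Ring A is the benzo ring, ring B the catechol ring, ring C the veratryl ring.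

Assumption: (R)-DTBM-SEGPHOS–CuH is taken to deliver hydride to the face of C4 that gives (4R). The sense of induction has to be checked on the first run, and the (S)-ligand is used if it is the opposite.

Step 1
Reactants: 1 4-hydroxyphenyl benzoate
Product: 2 3-bromo-4-hydroxyphenyl benzoate
Conditions: NBS (1.0 equiv), MeCN, 0 °C to rt
Reagents that add atoms: N-bromosuccinimide, O=C1CCC(=O)N1Br
Why: Electrophilic aromatic bromination: the free hydroxyl is a far stronger donor than the benzoyloxy group and its para position is occupied, so bromine should enter ortho to OH, at the carbon that becomes C6.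

Step 2
Reactants: 2 3-bromo-4-hydroxyphenyl benzoate
Product: 3 4-(benzyloxy)-3-bromophenyl benzoate
Conditions: BnBr, K2CO3, DMF, rt
Reagents that add atoms: benzyl bromide, BrCc1ccccc1
Why: Williamson ether synthesis on the only free phenol puts the benzyl group on the oxygen that becomes O7, while the benzoate keeps the future O1 masked under the mild carbonate conditions.

Step 3
Reactants: 3 4-(benzyloxy)-3-bromophenyl benzoate; 4 3,4-dimethoxystyrene; 5 9-borabicyclo[3.3.1]nonane (9-BBN-H)
Product: 8 4-(benzyloxy)-3-[2-(3,4-dimethoxyphenyl)ethyl]phenol, via borane adduct 6 (not isolated), via coupled benzoate 7 (not isolated)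
Conditions: 4, 5, THF, 0 °C to rt; then 3, PdCl2(dppf) (cat.), aq K3PO4, DMF, 60 °C; then aq NaOH, MeOH, rt; HCl work-up
Reagents that add atoms: none
Why: Anti-Markovnikov hydroboration of the styrene and B-alkyl Suzuki–Miyaura coupling join C6 to the saturated two-carbon bridge without any hydrogenation that would endanger the benzyl ether, and saponification of the aryl benzoate in the same flask frees the phenol oxygen that becomes O1.

Step 4
Reactants: 9 3,4-bis(benzyloxy)benzaldehyde
Product: 10 1,2-bis(benzyloxy)-4-(2,2-dibromoethenyl)benzene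
Conditions: CBr4, PPh3, CH2Cl2, 0 °C
Reagents that add atoms: carbon tetrabromide, BrC(Br)(Br)Br
Why: Corey–Fuchs olefination (Wittig-type reaction of the dibromomethylene ylide) converts the aldehyde into the 1,1-dibromoalkene and tolerates aryl benzyl ethers.

Step 5
Reactants: 10 1,2-bis(benzyloxy)-4-(2,2-dibromoethenyl)benzene; 11 n-butyllithium
Product: 13 3-[3,4-bis(benzyloxy)phenyl]prop-2-ynoic acid, via lithium acetylide 12 (not isolated)
Conditions: n-BuLi (2.2 equiv), THF, −78 °C; then CO2, −78 °C to rt; 1 M HCl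
Reagents that add atoms: carbon dioxide, O=C=O
Why: Second stage of the Corey–Fuchs sequence: bromine–lithium exchange, Fritsch–Buttenberg–Wiechell-type rearrangement and deprotonation give acetylide 12, whose carboxylation with CO2 supplies C2.

Step 6
Reactants: 13 3-[3,4-bis(benzyloxy)phenyl]prop-2-ynoic acid
Product: 14 (Z)-3-[3,4-bis(benzyloxy)phenyl]-3-iodoprop-2-enoic acid
Conditions: NaI, AcOH, 90 °C
Reagents that add atoms: sodium iodide, [Na+].[I-]
Why: Hydroiodination of an alkynoic acid (net anti addition of HI): iodide should enter at the benzylic β-carbon (future C4) both for the conjugate-addition and for the aryl-stabilised vinyl-cation pathway, and the alkene geometry has no consequence for step 8.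

Step 7
Reactants: 8 4-(benzyloxy)-3-[2-(3,4-dimethoxyphenyl)ethyl]phenol; 14 (Z)-3-[3,4-bis(benzyloxy)phenyl]-3-iodoprop-2-enoic acid
Product: 15 4-(benzyloxy)-3-[2-(3,4-dimethoxyphenyl)ethyl]phenyl (Z)-3-[3,4-bis(benzyloxy)phenyl]-3-iodoprop-2-enoate
Conditions: DCC, DMAP (cat.), CH2Cl2, 0 °C
Reagents that add atoms: none
Why: Steglich esterification joins the two halves through C2–O1 under nearly neutral conditions at low temperature, which should avoid base-induced loss of HI from the β-iodoacrylate.

Step 8
Reactants: 15 4-(benzyloxy)-3-[2-(3,4-dimethoxyphenyl)ethyl]phenyl (Z)-3-[3,4-bis(benzyloxy)phenyl]-3-iodoprop-2-enoate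
Product: 19 7-(benzyloxy)-4-[3,4-bis(benzyloxy)phenyl]-6-[2-(3,4-dimethoxyphenyl)ethyl]-2H-chromen-2-one, via vinyl radical 16 (not isolated), via spiro radical 17 (not isolated), via ring-expanded radical 18 (not isolated)
Conditions: fac-Ir(ppy)3 (cat.), K2HPO4, degassed MeCN, blue LEDs, rt
Reagents that add atoms: none
Why: Proposed new method: excited fac-Ir(ppy)3 should reduce the C4–I bond of 15 to iodide and the linear, aryl-conjugated vinyl radical 16 (both alkene isomers of 15 give the same radical), which adds to the ester-bearing ipso carbon of ring A in a dearomatising 5-exo-trig closure (C4–C4a made) to spiro radical 17; 17 is a β-(acyloxy)alkyl radical and should undergo a Surzur–Tanner-type 1,2-acyloxy shift that moves O1 from C4a to C8a (O1–C8a made, the five-membered spirolactone expanding to the six-membered pyranone, formally a 6-endo closure of O1 on C8a) to give 18, which Ir(IV) oxidises and K2HPO4 deprotonates to coumarin 19, so that the step is redox-neutral. The closest known reaction type is the radical addition/ipso-cyclisation/1,2-ester migration of aryl 3-arylpropiolates to 3-substituted 4-arylcoumarins, in which a para substituent of the phenol ends up at C7; only the source of the vinyl radical is new, and it is chosen so that C3 carries hydrogen and no auxiliary group has to be cut off. No stereocentre is carried forward: the spiro carbon of 17 and C8a of 18 are erased on rearomatisation, and C4 leaves the step sp2, to be set in step 9. Ipso attack rather than direct ortho attack is needed and is secured by the faster 5-exo mode and by the para benzyloxy group on C7, which stabilises 17. Migration to C8a rather than to C5 is needed and is secured by the C6 side chain, which crowds C5. Oxidation of 17 to a spirotrienone has to stay slower than the shift, for which O7 is kept as an ether and the oxidant Ir(IV) is present only in trace concentration.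

Step 9
Reactants: 19 7-(benzyloxy)-4-[3,4-bis(benzyloxy)phenyl]-6-[2-(3,4-dimethoxyphenyl)ethyl]-2H-chromen-2-one; 20 pinacolborane
Product: 22 (4R)-7-(benzyloxy)-4-[3,4-bis(benzyloxy)phenyl]-6-[2-(3,4-dimethoxyphenyl)ethyl]-3,4-dihydro-2H-chromen-2-one, via boron enolate 21 (not isolated)
Conditions: Cu(OAc)2 (cat.), (R)-DTBM-SEGPHOS (cat.), HBpin, toluene, rt; then aq NH4Cl
Reagents that add atoms: none
Why: Copper hydride-catalysed asymmetric conjugate reduction (1,4-hydroboration) of a 4-arylcoumarin: the ligand-bound Cu–H should deliver hydride to one face of C4 of the flat, ring-locked acceptor and so set (4R) under catalyst control, while boron enolate 21 parks the lactone against 1,2-over-reduction until the aqueous quench protonates C3.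

Step 10
Reactants: 22 (4R)-7-(benzyloxy)-4-[3,4-bis(benzyloxy)phenyl]-6-[2-(3,4-dimethoxyphenyl)ethyl]-3,4-dihydro-2H-chromen-2-one
Product: 23 (4R)-4-(3,4-dihydroxyphenyl)-6-[2-(3,4-dimethoxyphenyl)ethyl]-7-hydroxy-3,4-dihydro-2H-chromen-2-one
Conditions: H2 (1 atm), 10% Pd/C, EtOAc–THF, rt
Reagents that add atoms: none
Why: Catalytic hydrogenolysis removes the three aryl benzyl ethers under neutral, aprotic conditions that leave the lactone, the two methyl ethers and the non-epimerisable C4 centre untouched.

**Compound list**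

1 | 4-hydroxyphenyl benzoate | O=C(Oc1ccc(O)cc1)c1ccccc1 | starting material
2 | 3-bromo-4-hydroxyphenyl benzoate | O=C(Oc1ccc(O)c(Br)c1)c1ccccc1 | intermediate
3 | 4-(benzyloxy)-3-bromophenyl benzoate | O=C(Oc1ccc(OCc2ccccc2)c(Br)c1)c1ccccc1 | intermediate
4 | 3,4-dimethoxystyrene | C=Cc1ccc(OC)c(OC)c1 | starting material
5 | 9-borabicyclo[3.3.1]nonane (9-BBN-H) | B1C2CCCC1CCC2 | starting material
6 | 9-[2-(3,4-dimethoxyphenyl)ethyl]-9-borabicyclo[3.3.1]nonane (borane adduct) | COc1ccc(CCB2C3CCCC2CCC3)cc1OC | intermediate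
7 | 4-(benzyloxy)-3-[2-(3,4-dimethoxyphenyl)ethyl]phenyl benzoate (coupled benzoate) | COc1ccc(CCc2cc(OC(=O)c3ccccc3)ccc2OCc2ccccc2)cc1OC | intermediate
8 | 4-(benzyloxy)-3-[2-(3,4-dimethoxyphenyl)ethyl]phenol | COc1ccc(CCc2cc(O)ccc2OCc2ccccc2)cc1OC | intermediate
9 | 3,4-bis(benzyloxy)benzaldehyde | O=Cc1ccc(OCc2ccccc2)c(OCc2ccccc2)c1 | starting material
10 | 1,2-bis(benzyloxy)-4-(2,2-dibromoethenyl)benzene | BrC(Br)=Cc1ccc(OCc2ccccc2)c(OCc2ccccc2)c1 | intermediate
11 | n-butyllithium | [Li]CCCC | starting material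
12 | lithium [3,4-bis(benzyloxy)phenyl]acetylide | [Li]C#Cc1ccc(OCc2ccccc2)c(OCc2ccccc2)c1 | intermediate
13 | 3-[3,4-bis(benzyloxy)phenyl]prop-2-ynoic acid | OC(=O)C#Cc1ccc(OCc2ccccc2)c(OCc2ccccc2)c1 | intermediate
14 | (Z)-3-[3,4-bis(benzyloxy)phenyl]-3-iodoprop-2-enoic acid | OC(=O)/C=C(\I)c1ccc(OCc2ccccc2)c(OCc2ccccc2)c1 | intermediate
15 | 4-(benzyloxy)-3-[2-(3,4-dimethoxyphenyl)ethyl]phenyl (Z)-3-[3,4-bis(benzyloxy)phenyl]-3-iodoprop-2-enoate | COc1ccc(CCc2cc(OC(=O)/C=C(\I)c3ccc(OCc4ccccc4)c(OCc4ccccc4)c3)ccc2OCc2ccccc2)cc1OC | intermediate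
16 | C4-centred α-aryl vinyl radical from 15 | COc1ccc(CCc2cc(OC(=O)C=[C]c3ccc(OCc4ccccc4)c(OCc4ccccc4)c3)ccc2OCc2ccccc2)cc1OC | intermediate
17 | spirolactone cyclohexadienyl radical (C4 and O1 both on C4a, radical drawn at C8a, spiro centre unassigned) | O=C1C=C(c2ccc(OCc3ccccc3)c(OCc3ccccc3)c2)C2(O1)[CH]C=C(OCc1ccccc1)C(CCc1ccc(OC)c(OC)c1)=C2 | intermediate
18 | ring-expanded cyclohexadienyl radical (O1 and H on C8a, radical drawn at C4a) | O=C1C=C(c2ccc(OCc3ccccc3)c(OCc3ccccc3)c2)[C]2C=C(CCc3ccc(OC)c(OC)c3)C(OCc3ccccc3)=CC2O1 | intermediate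
19 | 7-(benzyloxy)-4-[3,4-bis(benzyloxy)phenyl]-6-[2-(3,4-dimethoxyphenyl)ethyl]-2H-chromen-2-one | COc1ccc(CCc2cc3c(cc2OCc2ccccc2)OC(=O)C=C3c2ccc(OCc3ccccc3)c(OCc3ccccc3)c2)cc1OC | intermediate
20 | pinacolborane | CC1(C)OBOC1(C)C | starting material
21 | (4R)-2-(pinacolatoboryloxy)-4H-chromene (boron enolate of 22) | COc1ccc(CCc2cc3c(cc2OCc2ccccc2)OC(OB2OC(C)(C)C(C)(C)O2)=C[C@@H]3c2ccc(OCc3ccccc3)c(OCc3ccccc3)c2)cc1OC | intermediate
22 | (4R)-7-(benzyloxy)-4-[3,4-bis(benzyloxy)phenyl]-6-[2-(3,4-dimethoxyphenyl)ethyl]-3,4-dihydro-2H-chromen-2-one | COc1ccc(CCc2cc3c(cc2OCc2ccccc2)OC(=O)C[C@@H]3c2ccc(OCc3ccccc3)c(OCc3ccccc3)c2)cc1OC | intermediate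
23 | (4R)-4-(3,4-dihydroxyphenyl)-6-[2-(3,4-dimethoxyphenyl)ethyl]-7-hydroxy-3,4-dihydro-2H-chromen-2-one | COc1ccc(CCc2cc3c(cc2O)OC(=O)C[C@@H]3c2ccc(O)c(O)c2)cc1OC | target

**Totals**

Total step count: 10.
Longest linear sequence: 7 (steps 1–3, then 7–10; equally steps 4–6, then 7–10).

**Steps most likely to fail**

1. Step 8 (proposed new method).
   - What may go wrong: the vinyl radical may abstract hydrogen before it cyclises, or it may close directly on an ortho carbon. The spiro radical may be over-oxidised with loss of the benzyl group, or the acyloxy shift may run toward C5.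
   - Fallback: it uses known chemistry and gives up the oxygen shift. It sets out from borane adduct 6 and acid 13 and comes back at 19. Commercial 4-bromoresorcinol is benzylated (BnBr, K2CO3) to 2,4-bis(benzyloxy)-1-bromobenzene F1. B-alkyl Suzuki–Miyaura coupling of F1 with 6 would give 2,4-bis(benzyloxy)-1-[2-(3,4-dimethoxyphenyl)ethyl]benzene F2. Hydrogenolysis (H2, Pd/C) would give 4-[2-(3,4-dimethoxyphenyl)ethyl]benzene-1,3-diol F3. Pd(II)/TFA alkyne hydroarylation (Fujiwara-type) of 13 with F3 in TFA–CH2Cl2 should attack para to one hydroxyl and lactonise onto the other, giving 4-[3,4-bis(benzyloxy)phenyl]-6-[2-(3,4-dimethoxyphenyl)ethyl]-7-hydroxy-2H-chromen-2-one F4. Benzylation of F4 (BnBr, K2CO3) gives 19.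

2. Step 9.
   - What may go wrong: facial selectivity may be poor, because the two aryl groups on C4 are alike in size and electron demand. Reduction may run on to the lactol, or the enolate may open by loss of the aryloxide.
   - Fallback: it sets out from 19 and comes back at 22. Aqueous NaOH opens the lactone to disodium (2Z)-3-{4-(benzyloxy)-5-[2-(3,4-dimethoxyphenyl)ethyl]-2-oxidophenyl}-3-[3,4-bis(benzyloxy)phenyl]prop-2-enoate F5. This salt is hydrogenated with a cationic Rh(I)–chiral bisphosphine catalyst under carboxylate direction, and the benzyl ethers survive the homogeneous conditions. Acidification would give (3R)-3-{4-(benzyloxy)-5-[2-(3,4-dimethoxyphenyl)ethyl]-2-hydroxyphenyl}-3-[3,4-bis(benzyloxy)phenyl]propanoic acid F6. F6 closes to 22 with catalytic TsOH in warm toluene.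

3. Step 6.
   - What may go wrong: the electron-rich arylpropiolic acid may protodecarboxylate, the hot acidic iodide may cleave a benzyl ether, or the addition may stay incomplete.
   - Fallback: it sets out from 13 (with 8) and comes back at 15, bypassing 14. Steglich esterification is done first and would give 4-(benzyloxy)-3-[2-(3,4-dimethoxyphenyl)ethyl]phenyl 3-[3,4-bis(benzyloxy)phenyl]prop-2-ynoate F7. This ester cannot decarboxylate and is the better acceptor, so HI can be added under milder conditions (LiI, AcOH, MeCN, 60–80 °C) to give 15.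

**Further compounds**

F1 | step 8 | 2,4-bis(benzyloxy)-1-bromobenzene | Brc1ccc(OCc2ccccc2)cc1OCc1ccccc1
F2 | step 8 | 2,4-bis(benzyloxy)-1-[2-(3,4-dimethoxyphenyl)ethyl]benzene | COc1ccc(CCc2ccc(OCc3ccccc3)cc2OCc2ccccc2)cc1OC
F3 | step 8 | 4-[2-(3,4-dimethoxyphenyl)ethyl]benzene-1,3-diol | COc1ccc(CCc2ccc(O)cc2O)cc1OC
F4 | step 8 | 4-[3,4-bis(benzyloxy)phenyl]-6-[2-(3,4-dimethoxyphenyl)ethyl]-7-hydroxy-2H-chromen-2-one | COc1ccc(CCc2cc3c(cc2O)OC(=O)C=C3c2ccc(OCc3ccccc3)c(OCc3ccccc3)c2)cc1OC
F5 | step 9 | disodium (2Z)-3-{4-(benzyloxy)-5-[2-(3,4-dimethoxyphenyl)ethyl]-2-oxidophenyl}-3-[3,4-bis(benzyloxy)phenyl]prop-2-enoate | COc1ccc(CCc2cc(c([O-])cc2OCc2ccccc2)/C(=C\C([O-])=O)c2ccc(OCc3ccccc3)c(OCc3ccccc3)c2)cc1OC.[Na+].[Na+]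
F6 | step 9 | (3R)-3-{4-(benzyloxy)-5-[2-(3,4-dimethoxyphenyl)ethyl]-2-hydroxyphenyl}-3-[3,4-bis(benzyloxy)phenyl]propanoic acid | OC(=O)C[C@@H](c1cc(CCc2ccc(OC)c(OC)c2)c(OCc2ccccc2)cc1O)c1ccc(OCc2ccccc2)c(OCc2ccccc2)c1
F7 | step 6 | 4-(benzyloxy)-3-[2-(3,4-dimethoxyphenyl)ethyl]phenyl 3-[3,4-bis(benzyloxy)phenyl]prop-2-ynoate | COc1ccc(CCc2cc(OC(=O)C#Cc3ccc(OCc4ccccc4)c(OCc4ccccc4)c3)ccc2OCc2ccccc2)cc1OC
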